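# Proposed synthesis of (2R,3S)-5'-geranyl-3',4',5,7-tetrahydroxyflavan-3-ol (16) by chiral sulfonium ylide epoxidation

## The problem

The target 16 is a flavan-3-ol. A chroman (rings A and C) carries the geranylated catechol ring B on C2 and a hydroxyl on C3, trans to each other, (2R,3S). Ring C has to be built from a phloroglucinol-type ring A and ring B through the three-carbon bridge C2–C3–C4. C2 and C3 are the only stereocentres and no remote centre can guide them. Either a reagent sets both together, or C2 is set first and directs C3 by substrate control; control of C2 from C3 is weak. The geranyl chain on C5' has two trisubstituted alkenes, one of fixed E geometry. This rules out dihydroxylation, peracid or dioxirane epoxidation, hydroboration and hydrogenolysis once the chain is in place, and strong acid would cyclise the chain onto the neighbouring C4' oxygen. The free pentaphenol is oxidised easily in base, and the benzylic C2–O1 bond para to the C4' oxygen can ionise and scramble C2. The enabling feature is that C2 and C3 are adjacent oxygen-bearing carbons, C2 is benzylic to ring B, and ring A is symmetric. A benzylic ylide of ring B can therefore add to an aldehyde carbon (C3) that already carries the ring A benzyl group (C4), and either ortho oxygen of ring A can later open the resulting trans epoxide at C2.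

## Retrosynthesis

**16 from 15.** The last cut removes the two methoxymethyl (MOM) ethers of ring B. Ring B is kept as MOM ethers and ring A as silyl ethers so that ring A can be freed by fluoride while ring B stays an ether. A free C4' phenol next to the epoxide would open it through a quinone methide and lose C2. MOM is also the group that tolerates the aryllithium needed for geranylation, where an ortho silyl ether would migrate to carbon. The forward step needs acetal cleavage mild enough for the geranyl chain.

**15 from 13 through 14.** The O1–C2 bond is cut. In the forward direction the three silyl ethers of 13 are removed and a ring A ortho phenol of the epoxy triphenol 14 opens the epoxide at benzylic C2 with inversion. The (2S,3S) trans epoxide maps onto the (2R,3S) trans flavanol, and the epoxide oxygen becomes the C3 hydroxyl. The diol/Mitsunobu and orthoester closures need an osmium-based dihydroxylation that the geranyl alkenes forbid. The forward reaction must close in the 6-endo mode at C2 rather than 5-exo at C3, which the para-alkoxy aryl group on C2 secures under mild acid.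

**13 from 7 and 11 (key disconnection).** The C2–C3 bond and the C2–O bond of the oxirane are cut together. The sulfonium salt 12, formed from benzyl bromide 7 and isothiocineole, is deprotonated to an ylide that adds to arylacetaldehyde 11 and closes to the epoxide. Epoxidising a 1,3-diarylpropene would need an oxidant that also attacks the side chain; the ylide route uses none. The precursors are two simple arenes, each with one functional carbon. The forward reaction must be enantioselective, trans-selective, and faster than enolisation of 11.

**11 from 8.** C3 is added by one-carbon homologation. Persilylation of 2,4,6-trihydroxybenzaldehyde 8 gives 9, a methoxymethylene Wittig reaction gives enol ether 10, and mild hydrolysis gives 11. The alternative of methylenation, hydroboration and oxidation is one step longer and is kept as a reserve.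

**7 from 1 and 4.** The aryl–geranyl bond is cut next to the C4' oxygen. Bromide 1 has the right substitution pattern. After MOM protection (2) and reduction (3), bromine–lithium exchange gives the dilithio species 5, which is alkylated by geranyl bromide 4 at its primary carbon to give 6. An Appel reaction then gives 7. Electrophilic C-geranylation of a catechol is not regioselective, and palladium couplings of geranyl nucleophiles scramble the alkene geometry. The aryl-metal route keeps the E alkene.

## Roads not taken

**Alternative 1:** The cut is the C3=C4 bond of a flav-3-ene, with the C3 hydroxyl added afterwards.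
- Forward step: the diene ether A1 would be closed by the second-generation Grubbs catalyst to the 2H-chromene A2 with loss of ethylene. Hydroboration–oxidation of C3=C4 anti to the C2 aryl group would then give the trans alcohol.
- Merits: chromene-forming ring-closing metathesis is among the most dependable ring closures and is neutral. C3 would follow from C2 by substrate control, so only one centre has to be set by a reagent.
- Weak points: the two chain alkenes are hydroborated as readily as C3=C4, so the alcohol could only be made before geranylation, which pushes a metal-mediated coupling to the end. The chain alkenes can also enter metathesis. The stereocentre of A1 is a doubly activated benzylic aryl ether that must be made enantiopure on a hindered phenol and carried without ionisation.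
- Comparison: this road is ahead in the reliability of the ring closure. The chosen plan sets against it a construction with no alkene-reactive reagent and both centres fixed in one event.

**Alternative 2:** The cut is C4–C4a.
- Forward step: in aryl ether A3 the ring A oxygen is already on C2 and C3–C4 is a terminal epoxide. Catalytic Sc(OTf)3 would make the ring A carbon ortho to the ether oxygen attack C4, closing ring C and freeing the C3 hydroxyl in A4.
- Merits: both stereocentres exist before the closure and can come from an epoxy alcohol of secure origin. Ring A is symmetric, so either ortho carbon serves. No phenol has to be freed next to an epoxide, which is the delicate moment of the chosen route.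
- Weak points: the epoxide is not benzylic and needs a true Lewis acid. That acid meets the geranyl alkenes, which are cation–olefin partners, and the C2–O1 benzylic aryl ether, which can ionise and lose C2. The ring B pivalates damp this ionisation but must later be removed by base or hydride from an air-sensitive catechol. Attack at C3 to a dihydrobenzofuran competes, and A3 takes more steps to build than 7 and 11.
- Comparison: the stereochemical origin here is more predictable than an ylide addition to an enolisable aldehyde. The chosen plan sets against it an epoxide activated exactly at the carbon to be attacked, so catalytic Brønsted acid suffices, and a C2–O1 bond made last by stereospecific displacement.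

**Alternative 3:** The cuts are C3–C4 and O1–C2, an oxa-[4+2] annulation.
- Forward step: a chiral phosphoric acid would dehydrate hydroxybenzyl alcohol A5 to an ortho-quinone methide that adds to the (E)-alkenyl boronate A6, giving the trans 3-boryl chroman A7. Oxidation of C–B with retention (NaBO3·4H2O, harmless to the chain) and desilylation would finish.
- Merits: it is the shortest and most convergent road and is catalytic in the chiral controller, whereas the chosen plan uses a full equivalent of sulfide, although that is recoverable. The alkene geometry becomes the trans relationship, and no epoxide is handled.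
- Weak points: the reaction class is not established for alkenyl boronates. The attacking carbon bears boron and is a poor nucleophile. The methide from a primary benzylic alcohol is unstabilised and oligomerises. The catalyst would have to set two centres on a partner it does not bind. A5 also requires ring A to be desymmetrised to one free phenol.
- Comparison: if it worked as drawn it would be the better synthesis in step count. The chosen plan sets against it a key step of known type with an understood stereochemical model.

Key step: step 8

## Assumptions

- Compound 1 (3-bromo-4,5-dihydroxybenzaldehyde) is taken as a catalogue compound; if it had to be made, O-demethylation of 5-bromovanillin with AlCl3/pyridine would give it.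
- Sense of induction: the (1R,4R,5R) sulfide is taken to give (R,R) trans epoxides from benzylic ylides, so the (1S,4S,5S) enantiomer (from (S)-limonene) is used; if the facial sense proved opposite, the enantiomeric sulfide would be used with no other change.
- "Geranyl" means (2E)-3,7-dimethylocta-2,6-dien-1-yl throughout.

## Route

Step 1
Reactants: 1 3-bromo-4,5-dihydroxybenzaldehyde
Product: 2 3-bromo-4,5-bis(methoxymethoxy)benzaldehyde
Conditions: MOMCl, i-Pr2NEt, CH2Cl2, 0 °C to rt
Reagents that add atoms: chloromethyl methyl ether (MOMCl), COCCl
Why: O-alkylation of both phenols (MOM protection); the acetals tolerate organolithiums, fluoride and the later ylide chemistry, and the ortho oxygen will stabilise the aryllithium of step 3 by chelation.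

Step 2
Reactants: 2 3-bromo-4,5-bis(methoxymethoxy)benzaldehyde
Product: 3 [3-bromo-4,5-bis(methoxymethoxy)phenyl]methanol
Conditions: NaBH4, MeOH, 0 °C
Reagents that add atoms: none
Why: Borohydride reduction of the aldehyde removes the electrophile before halogen–metal exchange and provides the benzylic carbon that becomes C2; aryl bromide and acetals are inert.

Step 3
Reactants: 3 [3-bromo-4,5-bis(methoxymethoxy)phenyl]methanol; 4 geranyl bromide
Product: 6 [3-geranyl-4,5-bis(methoxymethoxy)phenyl]methanol, via dilithio species 5 (not isolated)
Conditions: n-BuLi (2.2 equiv), THF, −78 °C; CuBr·SMe2 (10 mol%), 4, −78 to 0 °C; H2O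
Reagents that add atoms: none
Why: The first equivalent of n-BuLi forms the alkoxide and the second performs bromine–lithium exchange to an ortho-alkoxy-stabilised aryllithium; copper-catalysed allylic substitution then occurs at the unhindered primary carbon of 4, so the chain is attached linearly with its E alkene intact, while the lithium alkoxide is too poor a nucleophile to compete.

Step 4
Reactants: 6 [3-geranyl-4,5-bis(methoxymethoxy)phenyl]methanol
Product: 7 3-geranyl-4,5-bis(methoxymethoxy)benzyl bromide
Conditions: CBr4, PPh3, CH2Cl2, 0 °C; used without chromatography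
Reagents that add atoms: carbon tetrabromide, BrC(Br)(Br)Br
Why: Appel reaction of an electron-rich benzylic alcohol under neutral conditions; alkenes and acetals are untouched, and the reactive para-alkoxybenzyl bromide is taken on at once.

Step 5
Reactants: 8 2,4,6-trihydroxybenzaldehyde
Product: 9 2,4,6-tris(tert-butyldimethylsilyloxy)benzaldehyde
Conditions: TBSCl, imidazole, DMF, rt
Reagents that add atoms: tert-butyldimethylsilyl chloride (TBSCl), CC(C)(C)[Si](C)(C)Cl
Why: Imidazole-promoted silylation of all three phenols; the silyl ethers survive ylides and brief dilute acid and are removed later by fluoride in the presence of the MOM ethers.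

Step 6
Reactants: 9 2,4,6-tris(tert-butyldimethylsilyloxy)benzaldehyde
Product: 10 1-(2-methoxyvinyl)-2,4,6-tris(tert-butyldimethylsilyloxy)benzene (E/Z mixture)
Conditions: Ph3P(CH2OMe)Cl, KN(SiMe3)2, THF, 0 °C; then 9, −78 °C to rt
Reagents that add atoms: (methoxymethyl)triphenylphosphonium chloride, COC[P+](c1ccccc1)(c1ccccc1)c1ccccc1.[Cl-]
Why: Wittig reaction of a non-enolisable aldehyde with the methoxymethylene ylide adds the carbon that becomes C3; the alkene geometry is irrelevant because it is lost on hydrolysis.

Step 7
Reactants: 10 1-(2-methoxyvinyl)-2,4,6-tris(tert-butyldimethylsilyloxy)benzene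
Product: 11 2-[2,4,6-tris(tert-butyldimethylsilyloxy)phenyl]acetaldehyde
Conditions: 1 M aq. HCl, THF, 0 °C to rt, short contact; used crude
Reagents that add atoms: water, O
Why: Acid-catalysed enol ether hydrolysis (C-protonation, hydration of the oxocarbenium ion, loss of methanol); the hindered aryl silyl ethers are slow to cleave in dilute acid, and the aldehyde is used immediately to avoid aldol condensation and air oxidation.

Step 8
Reactants: 7 3-geranyl-4,5-bis(methoxymethoxy)benzyl bromide; 11 2-[2,4,6-tris(tert-butyldimethylsilyloxy)phenyl]acetaldehyde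
Product: 13 (2S,3S)-2-[3-geranyl-4,5-bis(methoxymethoxy)phenyl]-3-[2,4,6-tris(tert-butyldimethylsilyloxy)benzyl]oxirane, via sulfonium tetrafluoroborate 12 (not isolated)
Conditions: (1S,4S,5S)-isothiocineole, AgBF4, CH2Cl2, 0 °C to rt; filter; then 11, phosphazene base P2-Et, CH2Cl2, −78 °C
Reagents that add atoms: none
Why: Silver-assisted S-alkylation of the sulfide by 7 on its exposed exo lone pair gives the single sulfonium diastereomer 12, and the phosphazene base removes the benzylic proton to give a semi-stabilised ylide. The ylide carbon adds to the aldehyde carbon of 11 to an anti betaine, which rotates so that the alkoxide is anti to sulfur and displaces the sulfide in a 3-exo-tet closure that forms C2–O and returns the sulfide. The closest known reaction type is the Corey–Chaykovsky epoxidation in its chiral-sulfide form, in which benzylsulfonium salts of isothiocineole convert aromatic and aliphatic aldehydes into trans epoxides. C2 is set by the sulfide: the gem-dimethyl group beside sulfur fixes the ylide rotamer and shields one face, so the aldehyde meets the open face. C3 is set relative to C2 by the preference for the anti betaine, which can only close to the trans oxirane. The step needs enantioselectivity, trans selectivity and addition in preference to enolisation. The electron-rich ring B makes the ylide reactive enough for betaine formation to be irreversible at −78 °C, and the two ortho silyloxy groups twist ring A out of conjugation with any enolate of 11, which lowers the acidity of its α-hydrogens. No oxidant is present, so the geranyl alkenes are not at risk.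

Step 9
Reactants: 13 (2S,3S)-2-[3-geranyl-4,5-bis(methoxymethoxy)phenyl]-3-[2,4,6-tris(tert-butyldimethylsilyloxy)benzyl]oxirane
Product: 15 (2R,3S)-2-[3-geranyl-4,5-bis(methoxymethoxy)phenyl]chromane-3,5,7-triol, via epoxy triphenol 14 (not isolated)
Conditions: TBAF, AcOH, THF, 0 °C; pH 7 work-up; then CSA (10 mol%), CH2Cl2/THF, −20 to 0 °C
Reagents that add atoms: none
Why: Acetic acid-buffered fluoride cleaves the three aryl silyl ethers without building up phenoxide, and catalytic acid then triggers the known phenol–epoxide cyclisation to a flavan-3-ol. Closure is 6-endo-tet at benzylic C2, where the para-alkoxy aryl group carries the developing positive charge, and proceeds with inversion to give 2R, while C3 keeps its oxygen and configuration; the two ortho phenols of ring A are equivalent. Pyridine–HF is avoided because it adds fluoride to activated benzylic epoxides.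

Step 10
Reactants: 15 (2R,3S)-2-[3-geranyl-4,5-bis(methoxymethoxy)phenyl]chromane-3,5,7-triol
Product: 16 (2R,3S)-2-(3-geranyl-4,5-dihydroxyphenyl)chromane-3,5,7-triol
Conditions: HCl (1.25 M in MeOH), rt, degassed, dark; monitored and stopped at full conversion
Reagents that add atoms: none
Why: Acid-catalysed transacetalisation of the two aryl MOM ethers to dimethoxymethane, a reaction type used on prenylated and geranylated polyphenols; dilute acid at room temperature is below the threshold for cyclising the chain onto the C4' phenol or ionising C2–O1, and exclusion of air protects the catechol.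

## Compound list

1 | 3-bromo-4,5-dihydroxybenzaldehyde | O=Cc1cc(O)c(O)c(Br)c1 | starting material
2 | 3-bromo-4,5-bis(methoxymethoxy)benzaldehyde | O=Cc1cc(OCOC)c(OCOC)c(Br)c1 | intermediate
3 | [3-bromo-4,5-bis(methoxymethoxy)phenyl]methanol | OCc1cc(OCOC)c(OCOC)c(Br)c1 | intermediate
4 | geranyl bromide, (2E)-1-bromo-3,7-dimethylocta-2,6-diene | CC(C)=CCC/C(C)=C/CBr | starting material
5 | lithium [3-lithio-4,5-bis(methoxymethoxy)phenyl]methanolate (dilithio species, formed in situ) | [Li]OCc1cc(OCOC)c(OCOC)c([Li])c1 | intermediate
6 | [3-geranyl-4,5-bis(methoxymethoxy)phenyl]methanol | CC(C)=CCC/C(C)=C/Cc1cc(CO)cc(OCOC)c1OCOC | intermediate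
7 | 3-geranyl-4,5-bis(methoxymethoxy)benzyl bromide | CC(C)=CCC/C(C)=C/Cc1cc(CBr)cc(OCOC)c1OCOC | intermediate
8 | 2,4,6-trihydroxybenzaldehyde | O=Cc1c(O)cc(O)cc1O | starting material
9 | 2,4,6-tris(tert-butyldimethylsilyloxy)benzaldehyde | O=Cc1c(O[Si](C)(C)C(C)(C)C)cc(O[Si](C)(C)C(C)(C)C)cc1O[Si](C)(C)C(C)(C)C | intermediate
10 | 1-(2-methoxyvinyl)-2,4,6-tris(tert-butyldimethylsilyloxy)benzene (E/Z mixture) | COC=Cc1c(O[Si](C)(C)C(C)(C)C)cc(O[Si](C)(C)C(C)(C)C)cc1O[Si](C)(C)C(C)(C)C | intermediate
11 | 2-[2,4,6-tris(tert-butyldimethylsilyloxy)phenyl]acetaldehyde | O=CCc1c(O[Si](C)(C)C(C)(C)C)cc(O[Si](C)(C)C(C)(C)C)cc1O[Si](C)(C)C(C)(C)C | intermediate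
12 | (1S,4S,5S,6S)-6-[3-geranyl-4,5-bis(methoxymethoxy)benzyl]-4,7,7-trimethyl-6-thiabicyclo[3.2.1]octan-6-ium tetrafluoroborate (formed in situ) | C[C@H]1CC[C@H]2C[C@@H]1[S@+](Cc1cc(OCOC)c(OCOC)c(C/C=C(\C)CCC=C(C)C)c1)C2(C)C.F[B-](F)(F)F | intermediate
13 | (2S,3S)-2-[3-geranyl-4,5-bis(methoxymethoxy)phenyl]-3-[2,4,6-tris(tert-butyldimethylsilyloxy)benzyl]oxirane | CC(C)=CCC/C(C)=C/Cc1cc([C@@H]2O[C@H]2Cc2c(O[Si](C)(C)C(C)(C)C)cc(O[Si](C)(C)C(C)(C)C)cc2O[Si](C)(C)C(C)(C)C)cc(OCOC)c1OCOC | intermediate
14 | 2-{[(2S,3S)-3-[3-geranyl-4,5-bis(methoxymethoxy)phenyl]oxiran-2-yl]methyl}benzene-1,3,5-triol (formed in situ) | CC(C)=CCC/C(C)=C/Cc1cc([C@@H]2O[C@H]2Cc2c(O)cc(O)cc2O)cc(OCOC)c1OCOC | intermediate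
15 | (2R,3S)-2-[3-geranyl-4,5-bis(methoxymethoxy)phenyl]chromane-3,5,7-triol | CC(C)=CCC/C(C)=C/Cc1cc([C@H]2Oc3cc(O)cc(O)c3C[C@@H]2O)cc(OCOC)c1OCOC | intermediate
16 | (2R,3S)-2-(3-geranyl-4,5-dihydroxyphenyl)chromane-3,5,7-triol | CC(C)=CCC/C(C)=C/Cc1cc([C@H]2Oc3cc(O)cc(O)c3C[C@@H]2O)cc(O)c1O | target

## Step count and least certain steps

Total: 10 steps. Longest linear sequence: 7 steps (steps 1–4, 8, 9 and 10, from 1 to 16); the ring A branch (steps 5–7) joins at step 8.

**Step 8 (key step).**
- Risk: proton transfer from the α-position of 11 to the ylide or the phosphazene base may outrun carbonyl addition, followed by aldol self-condensation. Anti-selective addition is also less pronounced for an aliphatic aldehyde than for an aromatic one, which would erode the trans preference.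
- Fallback: the same ylide is generated without strong base by carbene transfer. It sets out from 6, which MnO2 would oxidise to 3-geranyl-4,5-bis(methoxymethoxy)benzaldehyde F1. Condensation with TsNHNH2 would give the N-tosylhydrazone F2, and NaOMe its sodium salt F3. Warming F3 with a phase-transfer catalyst in MeCN releases the aryldiazomethane F4 slowly. Rh2(OAc)4 turns F4 into a carbenoid that the same sulfide intercepts, and the ylide then meets 11 at low stationary concentration in a neutral medium. The sulfide has to be in sufficient excess to outcompete the chain alkenes for the carbenoid. The sequence returns to the route at 13.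

**Step 10.**
- Risk: protonation of the C2''=C3'' alkene and capture by the freed C4' phenol (ring closure of the chain), or addition of methanol to the terminal alkene, before both acetals have gone.
- Fallback: non-protic cleavage from 15 with TMSOTf and 2,2'-bipyridyl in CH2Cl2 at 0 °C. This exchanges the aryl MOM groups for silyl groups and silylates the free hydroxyls, giving the pentakis(trimethylsilyl) ether F5. Hydrolysis in wet THF with a trace of acetic acid then returns to the route at 16.

**Step 3.**
- Risk: incomplete bromine–lithium exchange or quenching of the aryllithium, allylic transposition (attack at the tertiary carbon of 4), or O-alkylation of the alkoxide.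
- Fallback: the roles are changed to aryl boron plus allyl electrophile. Miyaura borylation of 3 (B2pin2, Pd(dppf)Cl2, KOAc, dioxane, 80 °C) would give [4,5-bis(methoxymethoxy)-3-(4,4,5,5-tetramethyl-1,3,2-dioxaborolan-2-yl)phenyl]methanol F6. Suzuki–Miyaura allyl–aryl coupling with 4 (Pd(PPh3)4, Cs2CO3, THF/H2O) then attaches the chain at the primary terminus of the allyl–palladium intermediate and returns to the route at 6.

**Step 7.**
- Risk: loss of the unhindered para silyl ether in aqueous acid, or aldol condensation and air oxidation of 11 during handling.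
- Fallback: an acid-free homologation from 9. Wittig methylenation (Ph3P=CH2) would give 2,4,6-tris(tert-butyldimethylsilyloxy)styrene F7. Hydroboration with 9-BBN and oxidation with NaBO3·4H2O would give 2-[2,4,6-tris(tert-butyldimethylsilyloxy)phenyl]ethanol F8. Dess–Martin oxidation buffered with NaHCO3 returns to the route at 11.

**Step 9.**
- Risk: closure in the wrong mode, with a phenoxide formed under fluoride attacking C3 in a 5-exo fashion, or acid-induced hydride shift of the activated epoxide to a benzyl ketone.
- Fallback: the epoxide is taken out of play before the phenols are freed. Acid-catalysed methanolysis of 13 at C2 (CSA, MeOH, −20 °C) would give (2S)-1-[3-geranyl-4,5-bis(methoxymethoxy)phenyl]-1-methoxy-3-[2,4,6-tris(tert-butyldimethylsilyloxy)phenyl]propan-2-ol F9 (C1 epimers). TBAF/AcOH would give the corresponding triphenol F10. Acid-mediated ionisation of the benzylic methyl ether and capture by the ring A phenol then closes ring C with the thermodynamic preference for the 2,3-trans chroman and returns to the route at 15. This gives up stereospecificity at C2 for stereoselectivity.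

## Further compounds

F1 | step 8 | 3-geranyl-4,5-bis(methoxymethoxy)benzaldehyde | CC(C)=CCC/C(C)=C/Cc1cc(C=O)cc(OCOC)c1OCOC
F2 | step 8 | N'-[(E)-3-geranyl-4,5-bis(methoxymethoxy)benzylidene]-4-methylbenzenesulfonohydrazide | CC(C)=CCC/C(C)=C/Cc1cc(/C=N/NS(=O)(=O)c2ccc(C)cc2)cc(OCOC)c1OCOC
F3 | step 8 | sodium salt of tosylhydrazone F2 | CC(C)=CCC/C(C)=C/Cc1cc(/C=N/[N-]S(=O)(=O)c2ccc(C)cc2)cc(OCOC)c1OCOC.[Na+]
F4 | step 8 | [3-geranyl-4,5-bis(methoxymethoxy)phenyl]diazomethane | CC(C)=CCC/C(C)=C/Cc1cc(C=[N+]=[N-])cc(OCOC)c1OCOC
F5 | step 10 | (2R,3S)-2-[3-geranyl-4,5-bis(trimethylsilyloxy)phenyl]-3,5,7-tris(trimethylsilyloxy)chromane | CC(C)=CCC/C(C)=C/Cc1cc([C@H]2Oc3cc(O[Si](C)(C)C)cc(O[Si](C)(C)C)c3C[C@@H]2O[Si](C)(C)C)cc(O[Si](C)(C)C)c1O[Si](C)(C)C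
F6 | step 3 | [4,5-bis(methoxymethoxy)-3-(4,4,5,5-tetramethyl-1,3,2-dioxaborolan-2-yl)phenyl]methanol | OCc1cc(OCOC)c(OCOC)c(B2OC(C)(C)C(C)(C)O2)c1
F7 | step 7 | 2,4,6-tris(tert-butyldimethylsilyloxy)styrene | C=Cc1c(O[Si](C)(C)C(C)(C)C)cc(O[Si](C)(C)C(C)(C)C)cc1O[Si](C)(C)C(C)(C)C
F8 | step 7 | 2-[2,4,6-tris(tert-butyldimethylsilyloxy)phenyl]ethanol | OCCc1c(O[Si](C)(C)C(C)(C)C)cc(O[Si](C)(C)C(C)(C)C)cc1O[Si](C)(C)C(C)(C)C
F9 | step 9 | (2S)-1-[3-geranyl-4,5-bis(methoxymethoxy)phenyl]-1-methoxy-3-[2,4,6-tris(tert-butyldimethylsilyloxy)phenyl]propan-2-ol (C1 epimers) | CC(C)=CCC/C(C)=C/Cc1cc(C(OC)[C@@H](O)Cc2c(O[Si](C)(C)C(C)(C)C)cc(O[Si](C)(C)C(C)(C)C)cc2O[Si](C)(C)C(C)(C)C)cc(OCOC)c1OCOC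
F10 | step 9 | 2-{(2S)-3-[3-geranyl-4,5-bis(methoxymethoxy)phenyl]-2-hydroxy-3-methoxypropyl}benzene-1,3,5-triol (C3 epimers) | CC(C)=CCC/C(C)=C/Cc1cc(C(OC)[C@@H](O)Cc2c(O)cc(O)cc2O)cc(OCOC)c1OCOC
A1 | alternative 1 | (S)-1-[3,4-bis(triisopropylsilyloxy)-5-geranylphenyl]prop-2-en-1-yl 3,5-bis(triisopropylsilyloxy)-2-vinylphenyl ether | CC(C)=CCC/C(C)=C/Cc1cc([C@H](C=C)Oc2cc(O[Si](C(C)C)(C(C)C)C(C)C)cc(O[Si](C(C)C)(C(C)C)C(C)C)c2C=C)cc(O[Si](C(C)C)(C(C)C)C(C)C)c1O[Si](C(C)C)(C(C)C)C(C)C
A2 | alternative 1 | (S)-2-[3,4-bis(triisopropylsilyloxy)-5-geranylphenyl]-5,7-bis(triisopropylsilyloxy)-2H-chromene | CC(C)=CCC/C(C)=C/Cc1cc([C@H]2Oc3cc(O[Si](C(C)C)(C(C)C)C(C)C)cc(O[Si](C(C)C)(C(C)C)C(C)C)c3C=C2)cc(O[Si](C(C)C)(C(C)C)C(C)C)c1O[Si](C(C)C)(C(C)C)C(C)C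
A3 | alternative 2 | 3,5-bis(tert-butyldimethylsilyloxy)phenyl (R)-[3,4-bis(pivaloyloxy)-5-geranylphenyl][(S)-oxiran-2-yl]methyl ether | CC(C)=CCC/C(C)=C/Cc1cc([C@H]([C@@H]2CO2)Oc2cc(O[Si](C)(C)C(C)(C)C)cc(O[Si](C)(C)C(C)(C)C)c2)cc(OC(=O)C(C)(C)C)c1OC(=O)C(C)(C)C
A4 | alternative 2 | (2R,3S)-5,7-bis(tert-butyldimethylsilyloxy)-3',4'-bis(pivaloyloxy)-5'-geranylflavan-3-ol | CC(C)=CCC/C(C)=C/Cc1cc([C@H]2Oc3cc(O[Si](C)(C)C(C)(C)C)cc(O[Si](C)(C)C(C)(C)C)c3C[C@@H]2O)cc(OC(=O)C(C)(C)C)c1OC(=O)C(C)(C)C
A5 | alternative 3 | 3,5-bis(tert-butyldimethylsilyloxy)-2-(hydroxymethyl)phenol | OCc1c(O)cc(O[Si](C)(C)C(C)(C)C)cc1O[Si](C)(C)C(C)(C)C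
A6 | alternative 3 | 2-{(E)-2-[3,4-bis(tert-butyldimethylsilyloxy)-5-geranylphenyl]vinyl}-4,4,5,5-tetramethyl-1,3,2-dioxaborolane | CC(C)=CCC/C(C)=C/Cc1cc(/C=C/B2OC(C)(C)C(C)(C)O2)cc(O[Si](C)(C)C(C)(C)C)c1O[Si](C)(C)C(C)(C)C
A7 | alternative 3 | (2S,3S)-2-[3,4-bis(tert-butyldimethylsilyloxy)-5-geranylphenyl]-5,7-bis(tert-butyldimethylsilyloxy)-3-(4,4,5,5-tetramethyl-1,3,2-dioxaborolan-2-yl)chromane | CC(C)=CCC/C(C)=C/Cc1cc([C@H]2Oc3cc(O[Si](C)(C)C(C)(C)C)cc(O[Si](C)(C)C(C)(C)C)c3C[C@@H]2B4OC(C)(C)C(C)(C)O4)cc(O[Si](C)(C)C(C)(C)C)c1O[Si](C)(C)C(C)(C)C
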